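**Retrosynthetic overview**
1. Target ⇒ (O6 desilylation, O4 acetylation) ⇒ the trans-4,5-diol of the cyclopentenone with O6 silylated, in which O4–H is the only secondary hydroxyl.
2. Feature used: the carbocycle C1–C5, with its C1 ketone, C2=C3 alkene and trans pair O4/O5, is a ring-contracted 3-substituted 4-pyranone. The pyranone O becomes O4, pyranone C3 becomes C5, and the two carbons next to the ring oxygen become C4 and C3. Light closes C3–C4 and water supplies the C5–O bond.
3. The pyranone needs only the C6 stereocentre, set by oxazaborolidine-catalysed reduction of 3-tridecanoyl-4H-pyran-4-one and followed by O-silylation.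
4. The C5–C6 bond comes from a Nozaki–Hiyama–Kishi coupling of 3-iodo-4H-pyran-4-one with tridecanal.
5. Ring order: the purchased six-membered heterocycle is carried to step 6 and converted there into the only ring of the target. No other ring is formed.

Key step: step 6

**Remarks**
- Numbering: C1 ketone, C2=C3, C4 (acetoxy carbon), C5 (tertiary carbinol), C6 (side-chain carbinol). The SMILES reads 4R,5S,6S, with O4 and O5 trans, so O4 is cis to C6.
- CIP remark: silylation of O6 lifts C6 above C4 in the ranking at C5. The unchanged geometry is therefore written 5R in the silyl ethers and 5S in the target.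
- Design remark: because O4 is cis to C6, a free triol would offer acetone a cis-fused six-membered O4/O6 ketal (chair, H4 and H6 axial) in addition to the O5/O6 dioxolane. Sorting the hydroxyls after the contraction is therefore unsafe, and O6 is capped before it at no cost in steps.
- Assumption: 4H-pyran-4-one, tridecanal and all reagents are purchasable. The lipophilic substrate does not dissolve in pure water, so the aqueous medium is water-rich acetonitrile.

**Step 1**
Reactants: 1 4H-pyran-4-one
Product: 2 3-iodo-4H-pyran-4-one
Conditions: NIS (1.05 equiv), TFA (0.3 equiv), MeCN, 60 °C, dark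
Reagents that add atoms: N-iodosuccinimide, O=C1CCC(=O)N1I
Why: Electrophilic α-iodination of a vinylogous ester, in which C3 is the nucleophilic β-carbon of the ring enol ether, loss of the C3 proton restores the pyranone, and the first iodine deactivates the ring enough for one equivalent of NIS to stop at the mono-iodide.

**Step 2**
Reactants: 2 3-iodo-4H-pyran-4-one; 3 tridecanal
Product: 5 rac-3-(1-hydroxytridecyl)-4H-pyran-4-one, via alkenylchromium dichloride 4 (not isolated)
Conditions: CrCl2 (4 equiv), NiCl2 (2 mol %), DMF, rt
Reagents that add atoms: none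
Why: Nozaki–Hiyama–Kishi coupling, in which zerovalent nickel (from NiCl2 and CrCl2) inserts into the sp2 C–I bond and transmetallation gives the trivalent alkenylchromium 4, which adds only to the aldehyde and leaves the pyranone carbonyl and the electrophilic ring positions alone; C6 is formed racemic and is erased in step 3.

**Step 3**
Reactants: 5 rac-3-(1-hydroxytridecyl)-4H-pyran-4-one
Product: 6 3-tridecanoyl-4H-pyran-4-one
Conditions: Dess–Martin periodinane (1.2 equiv), CH2Cl2, 0 °C → rt
Reagents that add atoms: none
Why: Dess–Martin oxidation of an allylic-type secondary alcohol under neutral, non-aqueous conditions, which spares the nucleophile-sensitive 3-acylpyranone.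

**Step 4**
Reactants: 6 3-tridecanoyl-4H-pyran-4-one
Product: 7 3-[(1S)-1-hydroxytridecyl]-4H-pyran-4-one
Conditions: (R)-Me-CBS [(3aR)-1-methyl-3,3-diphenyltetrahydro-1H,3H-pyrrolo[1,2-c][1,3,2]oxazaborole, 0.2 equiv], BH3·SMe2 (0.7 equiv), THF, −20 °C, slow addition of 6; MeOH quench
Reagents that add atoms: none
Why: Corey–Bakshi–Shibata reduction, in which the ketone binds the catalyst boron anti to the larger sp2-branched pyranonyl group, so the (R)-catalyst should give the (S)-carbinol (the same sense as for aryl n-alkyl ketones), while the vinylogous-ester ring carbonyl is not reduced by borane at this temperature.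

**Step 5**
Reactants: 7 3-[(1S)-1-hydroxytridecyl]-4H-pyran-4-one
Product: 8 3-[(1S)-1-(tert-butyldimethylsilyloxy)tridecyl]-4H-pyran-4-one
Conditions: TBSOTf (1.2 equiv), 2,6-lutidine (2 equiv), CH2Cl2, −78 → 0 °C
Reagents that add atoms: tert-butyldimethylsilyl triflate, CC(C)(C)[Si](C)(C)OS(=O)(=O)C(F)(F)F
Why: Silyl ether formation with a silyl triflate and a non-nucleophilic base (no amine that could add to the ring), which caps O6 so that O4 is later the only secondary hydroxyl and removes the O6–H hydrogen bonds before the key step; C6 is not touched.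

**Step 6**
Reactants: 8 3-[(1S)-1-(tert-butyldimethylsilyloxy)tridecyl]-4H-pyran-4-one
Product: 11 (4R,5R)-4,5-dihydroxy-5-[(1S)-1-(tert-butyldimethylsilyloxy)tridecyl]cyclopent-2-en-1-one, via epoxide-fused oxyallyl zwitterion 9 (not isolated), via epoxy enol 10 (not isolated)
Conditions: hν 254 nm (low-pressure Hg lamps, quartz vessel or FEP flow coil), MeCN–H2O 3:1 (as much water as keeps 8 dissolved), 2 mM, Ar, 15 °C, stopped before full conversion; chromatography
Reagents that add atoms: water, O
Why: Excitation (π,π*) of the cross-conjugated divinyl-ketone unit of 8 triggers a photochemically allowed disrotatory 4π electrocyclisation that joins the two carbons flanking the ring oxygen (future C3 and C4) and so closes the five-membered carbocycle as the epoxide-fused 2-oxidocyclopentenyl cation 9; the closest known reaction type is exactly this, the photochemical ring contraction of alkyl-substituted 4-pyranones with capture of the zwitterion by water or an alcohol. Water adds to the allyl terminus that carries the side chain (future C5), where alkyl substitution concentrates the positive charge, and it can reach that carbon only anti to the epoxide, so O5 ends up trans to the former ring oxygen; enol 10 then pushes out the neighbouring epoxide C–O bond, which gives the C2=C3 enone and leaves the ring oxygen on C4 as O4–H. C4 and C5 are therefore fixed relative to each other by the bicyclic geometry of 9, and their sense relative to C6 is decided by the face to which the ring oxygen folds. A(1,3) strain should hold the C6–H in the ring plane beside the carbonyl (oxido) oxygen, which puts the silyloxy group on one face and the dodecyl chain on the other: folding of the ring oxygen away from the C6–O dipole and entry of water on the face remote from the chain both lead to 11, and the silyl cap removes the O6–H hydrogen bonds to the oxido and epoxide oxygens that would favour the opposite face. This facial bias has not been tested and may be modest, but because C6 is already set the other trans product is a diastereomer, so chromatography still delivers a single enantiomer. The step also needs capture to outrun the irreversible drift of 9 to the isomeric 2-pyranone, hence the high water content, and 254 nm light is taken up far more strongly by 8 than by the enone 11, which limits secondary photolysis.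

**Step 7**
Reactants: 11 (4R,5R)-4,5-dihydroxy-5-[(1S)-1-(tert-butyldimethylsilyloxy)tridecyl]cyclopent-2-en-1-one
Product: 12 (1R,5R)-5-hydroxy-4-oxo-5-[(1S)-1-(tert-butyldimethylsilyloxy)tridecyl]cyclopent-2-en-1-yl acetate
Conditions: Ac2O (1.5 equiv), pyridine, 0 °C → rt
Reagents that add atoms: acetic anhydride, CC(=O)OC(C)=O
Why: Standard O-acylation in which only the secondary allylic O4–H reacts, because the tertiary O5–H between the ketone and the silyloxy carbon is too hindered without forcing, and C5 carries no hydrogen, so acetate cannot be lost by β-elimination.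

**Step 8**
Reactants: 12 (1R,5R)-5-hydroxy-4-oxo-5-[(1S)-1-(tert-butyldimethylsilyloxy)tridecyl]cyclopent-2-en-1-yl acetate
Product: 13 (1R,5S)-5-hydroxy-5-[(1S)-1-hydroxytridecyl]-4-oxocyclopent-2-en-1-yl acetate (target)
Conditions: HF·pyridine, THF (plastic vessel), 0 °C → rt; NaHCO3 work-up
Reagents that add atoms: none
Why: Fluoride-driven desilylation under mildly acidic conditions, chosen over basic TBAF to avoid O4→O6 acetyl migration and retro-aldol cleavage of C5–C6; no stereocentre is touched.

**Compound list**
1 | 4H-pyran-4-one | O=C1C=COC=C1 | starting material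
2 | 3-iodo-4H-pyran-4-one | O=C1C=COC=C1I | intermediate
3 | tridecanal | CCCCCCCCCCCCC=O | starting material
4 | (4-oxo-4H-pyran-3-yl)chromium dichloride | O=C1C=COC=C1[Cr](Cl)Cl | intermediate
5 | rac-3-(1-hydroxytridecyl)-4H-pyran-4-one | CCCCCCCCCCCCC(O)C1=COC=CC1=O | intermediate
6 | 3-tridecanoyl-4H-pyran-4-one | CCCCCCCCCCCCC(=O)C1=COC=CC1=O | intermediate
7 | 3-[(1S)-1-hydroxytridecyl]-4H-pyran-4-one | CCCCCCCCCCCC[C@H](O)C1=COC=CC1=O | intermediate
8 | 3-[(1S)-1-(tert-butyldimethylsilyloxy)tridecyl]-4H-pyran-4-one | CCCCCCCCCCCC[C@H](O[Si](C)(C)C(C)(C)C)C1=COC=CC1=O | intermediate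
9 | 2-[(1S)-1-(tert-butyldimethylsilyloxy)tridecyl]-3-oxido-6-oxabicyclo[3.1.0]hex-3-en-2-ylium, epoxide oxygen on the future O4 face | CCCCCCCCCCCC[C@H](O[Si](C)(C)C(C)(C)C)[C+]1C([O-])=C[C@H]2O[C@@H]12 | intermediate
10 | 2-[(1S)-1-(tert-butyldimethylsilyloxy)tridecyl]-6-oxabicyclo[3.1.0]hex-3-ene-2,3-diol, tertiary OH anti to the epoxide | CCCCCCCCCCCC[C@H](O[Si](C)(C)C(C)(C)C)[C@@]1(O)C(O)=C[C@H]2O[C@@H]12 | intermediate
11 | (4R,5R)-4,5-dihydroxy-5-[(1S)-1-(tert-butyldimethylsilyloxy)tridecyl]cyclopent-2-en-1-one (O4/O5 trans; 6-O-TBS ether of the deacetyl target) | CCCCCCCCCCCC[C@H](O[Si](C)(C)C(C)(C)C)[C@@]1(O)C(=O)C=C[C@H]1O | intermediate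
12 | (1R,5R)-5-hydroxy-4-oxo-5-[(1S)-1-(tert-butyldimethylsilyloxy)tridecyl]cyclopent-2-en-1-yl acetate | CCCCCCCCCCCC[C@H](O[Si](C)(C)C(C)(C)C)[C@@]1(O)C(=O)C=C[C@H]1OC(C)=O | intermediate
13 | (1R,5S)-5-hydroxy-5-[(1S)-1-hydroxytridecyl]-4-oxocyclopent-2-en-1-yl acetate | CCCCCCCCCCCC[C@H](O)[C@@]1(O)C(=O)C=C[C@H]1OC(C)=O | target

**Total step count:** 8. **Longest linear sequence:** 8 (from 4H-pyran-4-one).

**Steps most likely to fail**

1. **Step 6.**
   - Risk: the ring oxygen may fold to both faces with little preference. Water may add at the unsubstituted allyl terminus, because the oxygen on C6 weakens the charge bias and the silyloxyalkyl group crowds C5. The zwitterion may also drain to the 2-pyranone isomer.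
   - Fallback (known, non-photochemical chemistry): it sets out from 3 and returns at 13.
   - The lithium enolate (LDA, THF, −78 °C) of purchased (S)-4-(tert-butyldimethylsilyloxy)cyclopent-2-en-1-one F1 is added to 3 to give the 4,5-trans aldol F2.
   - MsCl/Et3N gives the mesylate F3, and DBU eliminates it to the (E)-5-tridecylidene dienone F4.
   - OsO4 (cat.)/NMO should dihydroxylate the more substituted exocyclic alkene, syn and from the face opposite the C4 silyloxy group. For the E alkene this gives the 4R,5S,6S diol F5.
   - With O4 blocked, 2,2-dimethoxypropane/PPTS can only form the O5,O6-acetonide F6.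
   - TBAF/AcOH gives the free C4 alcohol F7, Ac2O/pyridine gives the acetate F8, and 80% aqueous AcOH at 40 °C removes the ketal.

2. **Step 4.**
   - Risk: the strongly Lewis-basic ring carbonyl may tie up borane and the catalyst boron, which would let uncatalysed reduction erode the enantiomeric purity. Hydride may also be delivered to the doubly activated ring position next to the acyl group.
   - Fallback: it sets out from 5, skips steps 3 and 4, and returns at 7.
   - It is a kinetic resolution with Burkholderia cepacia lipase (Amano PS) and vinyl acetate in MTBE at 30 °C, run slightly past half conversion.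
   - By the usual size rule for secondary alcohols (ring as the large group), the (R)-alcohol should be acylated to the (R)-acetate F9. The unreacted (S)-alcohol 7 is then separated by chromatography.

3. **Step 2.**
   - Risk: nickel insertion into the electron-poor iodide may be slow, the iodide may be reduced (protodeiodination) by divalent chromium, or the aldehyde may undergo reductive coupling.
   - Fallback: it sets out from 2 and returns at 5, replacing the nickel/chromium manifold by a polar organometallic addition.
   - Iodine–magnesium exchange with iPrMgCl·LiCl (THF, −78 °C) gives 3-chloromagnesio-4H-pyran-4-one F10, which is trapped at once with 3.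

**Further compounds**
F1 | step 6 | (S)-4-(tert-butyldimethylsilyloxy)cyclopent-2-en-1-one (purchased) | O=C1C=C[C@@H](O[Si](C)(C)C(C)(C)C)C1
F2 | step 6 | (4R,5S)-4-(tert-butyldimethylsilyloxy)-5-(1-hydroxytridecyl)cyclopent-2-en-1-one (4,5-trans, carbinol epimers) | CCCCCCCCCCCCC(O)[C@@H]1C(=O)C=C[C@H]1O[Si](C)(C)C(C)(C)C
F3 | step 6 | methanesulfonate of F2 | CCCCCCCCCCCCC(OS(C)(=O)=O)[C@@H]1C(=O)C=C[C@H]1O[Si](C)(C)C(C)(C)C
F4 | step 6 | (4R,5E)-4-(tert-butyldimethylsilyloxy)-5-tridecylidenecyclopent-2-en-1-one | CCCCCCCCCCCC/C=C1/C(=O)C=C[C@H]1O[Si](C)(C)C(C)(C)C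
F5 | step 6 | (4R,5S)-4-(tert-butyldimethylsilyloxy)-5-hydroxy-5-[(1S)-1-hydroxytridecyl]cyclopent-2-en-1-one | CCCCCCCCCCCC[C@H](O)[C@@]1(O)C(=O)C=C[C@H]1O[Si](C)(C)C(C)(C)C
F6 | step 6 | O5,O6-isopropylidene ketal of F5 (spiro dioxolane) | CCCCCCCCCCCC[C@@H]1OC(C)(C)O[C@@]12C(=O)C=C[C@H]2O[Si](C)(C)C(C)(C)C
F7 | step 6 | O5,O6-isopropylidene ketal with free O4–H | CCCCCCCCCCCC[C@@H]1OC(C)(C)O[C@@]12C(=O)C=C[C@H]2O
F8 | step 6 | O4-acetate of F7 | CCCCCCCCCCCC[C@@H]1OC(C)(C)O[C@@]12C(=O)C=C[C@H]2OC(C)=O
F9 | step 4 | (1R)-1-(4-oxo-4H-pyran-3-yl)tridecyl acetate | CCCCCCCCCCCC[C@@H](OC(C)=O)C1=COC=CC1=O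
F10 | step 2 | 3-chloromagnesio-4H-pyran-4-one | O=C1C=COC=C1[Mg]Cl
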